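The pyran ring C of the middle epicatechin unit is taken apart as a formal [4+2] adduct. Its ring oxygen O1 and its doubly benzylic C4 (between the middle ring A and C6 of the lower catechin) come from an ortho-quinone methide made from a diarylcarbinol. C2 and C3 come from a (Z)-β-silylstyrene, whose aryl group stabilises positive charge at C2 and whose silicon on C3 is the masked 3-hydroxyl. One acid-catalysed cycloaddition forms O1–C2 and C3–C4 and sets C2, C3 and C4; Tamao–Fleming oxidation then gives the 3-OH with retention. The upper epicatechin is attached last at C8, and hydrogenolysis removes all benzyl groups and two bromine caps.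

Key step: step 7

Assumption: the hand of the phosphoric acid that attacks the required face of C4 cannot be read from a close precedent; the acid used is whichever enantiomer a first experiment shows to give the natural middle unit.

Step 1
Reactants: 1 (+)-catechin
Product: 2 5,7,3′,4′-tetra-O-benzyl-(+)-catechin
Conditions: BnBr, K2CO3, DMF, 0 °C → rt
Reagents that add atoms: benzyl bromide BrCc1ccccc1
Why: Williamson etherification of the four phenols; K2CO3 does not deprotonate the secondary 3-OH, and no stereocentre is touched.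

Step 2
Reactants: 2 5,7,3′,4′-tetra-O-benzyl-(+)-catechin
Product: 3 8-bromo-5,7,3′,4′-tetra-O-benzyl-(+)-catechin
Conditions: NBS (1.0 equiv), CH2Cl2, −78 °C → rt
Reagents that add atoms: N-bromosuccinimide O=C1CCC(=O)N1Br
Why: Electrophilic aromatic bromination at C8, the most reactive position of the 5,7-dioxygenated ring A; the bromine blocks C8 so that step 4 can only engage C6, and it is removed in the last step.

Step 3
Reactants: 4 3,5-bis(benzyloxy)phenol
Product: 5 4,6-bis(benzyloxy)-2-hydroxybenzaldehyde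
Conditions: MgCl2, Et3N, (CH2O)n, MeCN, reflux; aq. HCl work-up
Reagents that add atoms: paraformaldehyde (formaldehyde C=O)
Why: Magnesium-phenoxide-directed ortho-formylation, which is specific for the position next to the free OH (the two ortho positions are equivalent), a second formaldehyde acting as hydride acceptor.

Step 4
Reactants: 5 4,6-bis(benzyloxy)-2-hydroxybenzaldehyde; 3 8-bromo-5,7,3′,4′-tetra-O-benzyl-(+)-catechin
Product: 7 [2-hydroxy-4,6-bis(benzyloxy)phenyl][8-bromo-5,7,3′,4′-tetra-O-benzylcatechin-6-yl]methanol (both epimers at the carbinol carbon), via diarylmethylium tetrafluoroborate 6 (not isolated)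
Conditions: HBF4·OEt2 (1.1 equiv), CH2Cl2, −40 → 0 °C; then aq. NaHCO3
Reagents that add atoms: none
Why: Acid-mediated Friedel–Crafts hydroxyalkylation in which the protonated salicylaldehyde is attacked by C6 of 3, the only free ring-A position; the hexa-oxygenated diarylmethylium ion should be too stabilised and too shielded by four ortho oxygens to arylate again, and bicarbonate returns the carbinol, whose two epimers converge on one planar intermediate in step 7.

Step 5
Reactants: 8 3,4-bis(benzyloxy)benzaldehyde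
Product: 9 1,2-bis(benzyloxy)-4-ethynylbenzene
Conditions: dimethyl (1-diazo-2-oxopropyl)phosphonate, K2CO3, MeOH, rt
Reagents that add atoms: dimethyl (1-diazo-2-oxopropyl)phosphonate CC(=O)C(=[N+]=[N-])P(=O)(OC)OC
Why: Seyferth–Gilbert homologation with the Ohira–Bestmann reagent converts the aldehyde into the terminal alkyne under mild base that leaves the benzyl ethers alone.

Step 6
Reactants: 9 1,2-bis(benzyloxy)-4-ethynylbenzene
Product: 10 (Z)-[2-(3,4-bis(benzyloxy)phenyl)ethenyl]dimethyl(phenyl)silane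
Conditions: [RuCl2(p-cymene)]2 (2.5 mol %), PhMe2SiH, CH2Cl2, 40 °C
Reagents that add atoms: dimethylphenylsilane C[SiH](C)c1ccccc1
Why: Ruthenium-catalysed trans-hydrosilylation of a terminal aryl alkyne, which adds Si–H anti and should give the β-(Z)-vinylsilane; the Z geometry is the source of the 2,3-cis relationship in step 7.

Step 7
Reactants: 7 [2-hydroxy-4,6-bis(benzyloxy)phenyl][8-bromo-5,7,3′,4′-tetra-O-benzylcatechin-6-yl]methanol; 10 (Z)-[2-(3,4-bis(benzyloxy)phenyl)ethenyl]dimethyl(phenyl)silane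
Product: 12 [3-deoxy-3-(dimethylphenylsilyl)-5,7,3′,4′-tetra-O-benzylepicatechin]-(4β→6)-[8-bromo-5,7,3′,4′-tetra-O-benzylcatechin] (2,3-cis-3,4-trans; silicon in place of the 3-hydroxyl), via ortho-quinone methide 11 (not isolated)
Conditions: 3,3′-bis(2,4,6-triisopropylphenyl)-1,1′-binaphthyl-2,2′-diyl hydrogen phosphate (TRIP, 10 mol %; the enantiomer that furnishes 12), 10 (3 equiv), 4 Å MS, PhCF3, 0 °C → rt
Reagents that add atoms: none
Why: Proposed new method: the chiral phosphoric acid dehydrates both epimers of 7 to the planar ortho-quinone methide 11, held as a hydrogen-bonded ion pair, and the silicon-bearing carbon of 10 (future C3) attacks the methide carbon C4 while the quinone-methide oxygen O1 closes on the styrene carbon (future C2), whose positive charge is stabilised by the 3,4-bis(benzyloxy)phenyl ring and by hyperconjugation with the C–Si bond. The closest known reaction type is the chiral-Brønsted-acid-catalysed inverse-electron-demand oxa-[4+2] cycloaddition of quinone methides from ortho-hydroxybenzhydrols with styrenes; the β-silylstyrene as two-carbon partner is the new element. Ring C of the middle unit closes as an asynchronous [4+2] (C3–C4 first, then six-membered O1–C2 closure inside the ion pair), which should outrun loss of silicon by ipso-substitution. C2 and C3 follow from suprafacial addition to the Z alkene (aryl and silicon cis), because rotation in the β-silyl cation is held back by hyperconjugation. C4 follows from the exo approach, in which the PhMe2Si group lies anti to the C4–C4a bond instead of being wedged between ring A and the C4 aryl group, so that silicon and the lower unit end up trans; the face of C4 that is attacked, and with it the absolute configuration of all three centres, is chosen by the chiral phosphate. The step needs regioselectivity (aryl on C2 and silicon on C3 polarise the alkene in the same sense), chemoselectivity against arylation by ring A of a second molecule (excess 10), and exo and facial selectivity (bulk of the silyl group and the catalyst).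

Step 8
Reactants: 12 [3-deoxy-3-(dimethylphenylsilyl)-5,7,3′,4′-tetra-O-benzylepicatechin]-(4β→6)-[8-bromo-5,7,3′,4′-tetra-O-benzylcatechin]
Product: 13 [5,7,3′,4′-tetra-O-benzylepicatechin]-(4β→6)-[8-bromo-5,7,3′,4′-tetra-O-benzylcatechin]
Conditions: t-BuOOH, CsOH·H2O, Bu4NF, DMF, 70 °C
Reagents that add atoms: tert-butyl hydroperoxide CC(C)(C)OO
Why: Tamao–Fleming oxidation under basic peroxide conditions, in which peroxide adds to silicon and first phenyl, then C3 migrate from silicon to oxygen with retention at C3; no electrophilic reagent is present that would attack the phloroglucinol rings, and in the favoured conformer (2-aryl equatorial, silicon and 4-aryl trans-diaxial) silicon is gauche to the C2–O1 bond, which disfavours β-elimination.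

Step 9
Reactants: 14 (−)-epicatechin
Product: 15 5,7,3′,4′-tetra-O-benzyl-(−)-epicatechin
Conditions: BnBr, K2CO3, DMF, 0 °C → rt
Reagents that add atoms: benzyl bromide BrCc1ccccc1
Why: Williamson etherification of the four phenols, as in step 1, with the 3-OH and both stereocentres untouched.

Step 10
Reactants: 15 5,7,3′,4′-tetra-O-benzyl-(−)-epicatechin
Product: 16 8-bromo-5,7,3′,4′-tetra-O-benzyl-(−)-epicatechin
Conditions: NBS (1.0 equiv), CH2Cl2, −78 °C → rt
Reagents that add atoms: N-bromosuccinimide O=C1CCC(=O)N1Br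
Why: Electrophilic aromatic bromination at C8 caps the nucleophilic position of the future electrophile, so that it cannot oligomerise through its own ring A in step 12.

Step 11
Reactants: 16 8-bromo-5,7,3′,4′-tetra-O-benzyl-(−)-epicatechin
Product: 17 8-bromo-5,7,3′,4′-tetra-O-benzyl-4β-(2-ethoxyethoxy)-(−)-epicatechin
Conditions: DDQ (2 equiv), 2-ethoxyethanol, CH2Cl2, rt
Reagents that add atoms: 2-ethoxyethanol CCOCCO
Why: Benzylic oxidation by hydride abstraction at C4 (cation stabilised by the oxygenated ring A), with capture by the alcohol trans to the 3-OH, which should give the 4β-ether.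

Step 12
Reactants: 13 [5,7,3′,4′-tetra-O-benzylepicatechin]-(4β→6)-[8-bromo-5,7,3′,4′-tetra-O-benzylcatechin]; 17 8-bromo-5,7,3′,4′-tetra-O-benzyl-4β-(2-ethoxyethoxy)-(−)-epicatechin
Product: 18 [8-bromo-5,7,3′,4′-tetra-O-benzylepicatechin]-(4β→8)-[5,7,3′,4′-tetra-O-benzylepicatechin]-(4β→6)-[8-bromo-5,7,3′,4′-tetra-O-benzylcatechin]
Conditions: TMSOTf (0.2 equiv), CH2Cl2, −78 → −40 °C
Reagents that add atoms: none
Why: Lewis-acid-mediated Friedel–Crafts interflavan coupling in which the ionised C4 cation of 17 is attacked trans to its 3-OH (4β) by C8 of the middle unit of 13, the most accessible electron-rich position left, since both other C8 positions carry bromine.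

Step 13
Reactants: 18 [8-bromo-5,7,3′,4′-tetra-O-benzylepicatechin]-(4β→8)-[5,7,3′,4′-tetra-O-benzylepicatechin]-(4β→6)-[8-bromo-5,7,3′,4′-tetra-O-benzylcatechin]
Product: 19 arecatannin B1
Conditions: H2 (1 atm), Pd(OH)2/C, Et3N, THF/MeOH/H2O, rt
Reagents that add atoms: none
Why: Hydrogenolysis cleaves the twelve benzyl ethers and both aryl C–Br bonds in one operation, with Et3N taking up HBr so that the acid-labile interflavan bonds are not exposed to acid; no stereocentre is affected.

Compound list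
1 | (+)-catechin | Oc1cc2c(c(O)c1)C[C@H](O)[C@@H](c1ccc(O)c(O)c1)O2 | starting material
2 | 5,7,3′,4′-tetra-O-benzyl-(+)-catechin | c1ccccc1COc1cc2c(c(OCc3ccccc3)c1)C[C@H](O)[C@@H](c1ccc(OCc3ccccc3)c(OCc3ccccc3)c1)O2 | intermediate
3 | 8-bromo-5,7,3′,4′-tetra-O-benzyl-(+)-catechin | c1ccccc1COc1c(Br)c2c(c(OCc3ccccc3)c1)C[C@H](O)[C@@H](c1ccc(OCc3ccccc3)c(OCc3ccccc3)c1)O2 | intermediate
4 | 3,5-bis(benzyloxy)phenol | Oc1cc(OCc2ccccc2)cc(OCc2ccccc2)c1 | starting material
5 | 4,6-bis(benzyloxy)-2-hydroxybenzaldehyde | O=Cc1c(O)cc(OCc2ccccc2)cc1OCc1ccccc1 | intermediate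
6 | [2-hydroxy-4,6-bis(benzyloxy)phenyl][8-bromo-5,7,3′,4′-tetra-O-benzylcatechin-6-yl]methylium tetrafluoroborate | Oc1cc(OCc2ccccc2)cc(OCc2ccccc2)c1[CH+]c1c(OCc2ccccc2)c(Br)c2c(c1OCc1ccccc1)C[C@H](O)[C@@H](c1ccc(OCc3ccccc3)c(OCc3ccccc3)c1)O2.F[B-](F)(F)F | intermediate
7 | [2-hydroxy-4,6-bis(benzyloxy)phenyl][8-bromo-5,7,3′,4′-tetra-O-benzylcatechin-6-yl]methanol (both epimers at the carbinol carbon) | OC(c1c(O)cc(OCc2ccccc2)cc1OCc1ccccc1)c1c(OCc2ccccc2)c(Br)c2c(c1OCc1ccccc1)C[C@H](O)[C@@H](c1ccc(OCc3ccccc3)c(OCc3ccccc3)c1)O2 | intermediate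
8 | 3,4-bis(benzyloxy)benzaldehyde | O=Cc1ccc(OCc2ccccc2)c(OCc2ccccc2)c1 | starting material
9 | 1,2-bis(benzyloxy)-4-ethynylbenzene | C#Cc1ccc(OCc2ccccc2)c(OCc2ccccc2)c1 | intermediate
10 | (Z)-[2-(3,4-bis(benzyloxy)phenyl)ethenyl]dimethyl(phenyl)silane | C[Si](C)(c1ccccc1)/C=C\c1ccc(OCc2ccccc2)c(OCc2ccccc2)c1 | intermediate
11 | ortho-quinone methide from 7 (methide geometry not fixed) | O=C1C=C(OCc2ccccc2)C=C(OCc2ccccc2)C1=Cc1c(OCc2ccccc2)c(Br)c2c(c1OCc1ccccc1)C[C@H](O)[C@@H](c1ccc(OCc3ccccc3)c(OCc3ccccc3)c1)O2 | intermediate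
12 | [3-deoxy-3-(dimethylphenylsilyl)-5,7,3′,4′-tetra-O-benzylepicatechin]-(4β→6)-[8-bromo-5,7,3′,4′-tetra-O-benzylcatechin] | c1ccccc1COc1cc(OCc3ccccc3)c2c(c1)O[C@H](c1ccc(OCc3ccccc3)c(OCc3ccccc3)c1)[C@H]([Si](C)(C)c1ccccc1)[C@H]2c1c(OCc3ccccc3)c(Br)c2c(c1OCc1ccccc1)C[C@H](O)[C@@H](c1ccc(OCc3ccccc3)c(OCc3ccccc3)c1)O2 | intermediate
13 | [5,7,3′,4′-tetra-O-benzylepicatechin]-(4β→6)-[8-bromo-5,7,3′,4′-tetra-O-benzylcatechin] | c1ccccc1COc1cc(OCc3ccccc3)c2c(c1)O[C@H](c1ccc(OCc3ccccc3)c(OCc3ccccc3)c1)[C@H](O)[C@H]2c1c(OCc3ccccc3)c(Br)c2c(c1OCc1ccccc1)C[C@H](O)[C@@H](c1ccc(OCc3ccccc3)c(OCc3ccccc3)c1)O2 | intermediate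
14 | (−)-epicatechin | Oc1cc(O)c2c(c1)O[C@H](c1ccc(O)c(O)c1)[C@H](O)C2 | starting material
15 | 5,7,3′,4′-tetra-O-benzyl-(−)-epicatechin | c1ccccc1COc1cc(OCc3ccccc3)c2c(c1)O[C@H](c1ccc(OCc3ccccc3)c(OCc3ccccc3)c1)[C@H](O)C2 | intermediate
16 | 8-bromo-5,7,3′,4′-tetra-O-benzyl-(−)-epicatechin | c1ccccc1COc1cc(OCc3ccccc3)c2c(c1Br)O[C@H](c1ccc(OCc3ccccc3)c(OCc3ccccc3)c1)[C@H](O)C2 | intermediate
17 | 8-bromo-5,7,3′,4′-tetra-O-benzyl-4β-(2-ethoxyethoxy)-(−)-epicatechin | c1ccccc1COc1cc(OCc3ccccc3)c2c(c1Br)O[C@H](c1ccc(OCc3ccccc3)c(OCc3ccccc3)c1)[C@H](O)[C@H]2OCCOCC | intermediate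
18 | [8-bromo-5,7,3′,4′-tetra-O-benzylepicatechin]-(4β→8)-[5,7,3′,4′-tetra-O-benzylepicatechin]-(4β→6)-[8-bromo-5,7,3′,4′-tetra-O-benzylcatechin] | c1ccccc1COc1cc(OCc3ccccc3)c2c(c1Br)O[C@H](c1ccc(OCc3ccccc3)c(OCc3ccccc3)c1)[C@H](O)[C@H]2c1c(OCc3ccccc3)cc(OCc3ccccc3)c2c1O[C@H](c1ccc(OCc3ccccc3)c(OCc3ccccc3)c1)[C@H](O)[C@H]2c1c(OCc3ccccc3)c(Br)c2c(c1OCc1ccccc1)C[C@H](O)[C@@H](c1ccc(OCc3ccccc3)c(OCc3ccccc3)c1)O2 | intermediate
19 | arecatannin B1 | Oc1cc(O)c2c(c1)O[C@H](c1ccc(O)c(O)c1)[C@H](O)[C@H]2c1c(O)cc(O)c2c1O[C@H](c1ccc(O)c(O)c1)[C@H](O)[C@H]2c1c(O)cc2c(c1O)C[C@H](O)[C@@H](c1ccc(O)c(O)c1)O2 | target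

Total step count: 13
Longest linear sequence: 7 steps (steps 1, 2, 4, 7, 8, 12, 13)

Steps most likely to fail

Step 7 (new method). What may go wrong is loss of silicon from the β-silyl cation before ring closure (alkenyl transfer instead of annulation), attack through the endo arrangement, or poor facial discrimination by the catalyst. The fallback uses known chemistry and takes the middle ring from epicatechin instead of building it. It sets out from 15 and 3. Oxidation of 15 at C4 with DDQ in the presence of 2-ethoxyethanol should give 5,7,3′,4′-tetra-O-benzyl-4β-(2-ethoxyethoxy)-(−)-epicatechin F1. Coupling of F1 with an excess of 3 (TMSOTf, CH2Cl2, −78 °C) should then give 13 directly, because C8 of 3 is capped and the C4 cation is attacked by C6 trans to the 3-OH. The route is rejoined at 13.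

Step 8. What may go wrong is Peterson-type β-elimination that opens ring C, or failure of peroxide to attack the hindered silicon. The fallback uses a silyl group that is unmasked by fluoride instead of basic peroxide. It sets out from 9: the same [RuCl2(p-cymene)]2-catalysed hydrosilylation with benzyldimethylsilane should give (Z)-benzyl[2-(3,4-bis(benzyloxy)phenyl)ethenyl]dimethylsilane F2. Cycloaddition of F2 with 7 as in step 7 should give the 3-(benzyldimethylsilyl) analogue of 12 F3. Bu4NF (THF, 0 °C) then cleaves the benzyl–silicon bond, and H2O2/KHCO3 (MeOH) oxidises the resulting silanol with retention. The route is rejoined at 13.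

Step 4. What may go wrong is acid-induced loss or migration of benzyl groups at the cation stage, or a second arylation. The fallback reverses the roles of the two rings and avoids acid. It sets out from 3: Vilsmeier–Haack formylation (POCl3, DMF) at C6 should give 8-bromo-6-formyl-5,7,3′,4′-tetra-O-benzyl-(+)-catechin F4. The bromomagnesium phenoxide of 4 (EtMgBr, toluene) then adds through its ortho carbon to F4 in a chelate-controlled ortho-hydroxyalkylation. The route is rejoined at 7.

Further compounds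
F1 | step 7 | 5,7,3′,4′-tetra-O-benzyl-4β-(2-ethoxyethoxy)-(−)-epicatechin | c1ccccc1COc1cc(OCc3ccccc3)c2c(c1)O[C@H](c1ccc(OCc3ccccc3)c(OCc3ccccc3)c1)[C@H](O)[C@H]2OCCOCC
F2 | step 8 | (Z)-benzyl[2-(3,4-bis(benzyloxy)phenyl)ethenyl]dimethylsilane | C[Si](C)(Cc1ccccc1)/C=C\c1ccc(OCc2ccccc2)c(OCc2ccccc2)c1
F3 | step 8 | [3-deoxy-3-(benzyldimethylsilyl)-5,7,3′,4′-tetra-O-benzylepicatechin]-(4β→6)-[8-bromo-5,7,3′,4′-tetra-O-benzylcatechin] | c1ccccc1COc1cc(OCc3ccccc3)c2c(c1)O[C@H](c1ccc(OCc3ccccc3)c(OCc3ccccc3)c1)[C@H]([Si](C)(C)Cc1ccccc1)[C@H]2c1c(OCc3ccccc3)c(Br)c2c(c1OCc1ccccc1)C[C@H](O)[C@@H](c1ccc(OCc3ccccc3)c(OCc3ccccc3)c1)O2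
F4 | step 4 | 8-bromo-6-formyl-5,7,3′,4′-tetra-O-benzyl-(+)-catechin | O=Cc1c(OCc2ccccc2)c(Br)c2c(c1OCc1ccccc1)C[C@H](O)[C@@H](c1ccc(OCc3ccccc3)c(OCc3ccccc3)c1)O2
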